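**Retrosynthetic overview**

1. Ring B is the dihydropyran O1–C2–C3–C4–C4a–C8a, fused through C4a=C8a to syncarpic ring A; ring C is the syncarpic acid unit on C2. Rings A and C both come from one dearomatised acylphloroglucinol and exist before ring B.
2. Last disconnection: C2–ring C. C2 is at the aldehyde oxidation level, so it is carried as a 2-methoxy acetal and exchanged for syncarpic acid at the end, with C2 under thermodynamic control.
3. Key disconnection: C4–C4a (closure of ring B) together with the CH2–CH(CH3)2 bond of the isobutyl group, by a nickel-catalysed reductive 6-exo cyclisation/alkylation of a C4a-bromo vinylogous ester with 2-bromopropane.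
4. Enabling feature: the enol-ether double bond C4a=C8a shared by rings A and B. Its vinylic C4a can carry bromine, and O1 on C8a can be tied to C2 as a mixed acetal, which puts the C4a–metal bond 6-exo to a vinyl group on C3.
5. C3 is set first by an organocatalytic α-vinylation of isovaleraldehyde; C4 follows from C3 in the ring closure; C2 follows from C3 and C4 in the last step.

Key step: step 8

Remark: the acetal carbon C2 is carried as a mixture of both epimers from the mixed acetal onward, because it is re-set in the last step; the SMILES leave it undefined there.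

**Route**

Step 1
Reactants: 1 2',4',6'-trihydroxyacetophenone
Product: 2 2-acetyl-3-hydroxy-4,4,6,6-tetramethylcyclohex-2-ene-1,5-dione (acetylsyncarpic acid)
Conditions: MeI, NaOMe, MeOH, 0 °C to reflux
Reagents that add atoms: iodomethane, CI
Why: Dearomatising exhaustive C-methylation of an acylphloroglucinol, the standard entry to acylsyncarpic acids; the two free ring carbons are each dimethylated and no stereocentre is formed.

Step 2
Reactants: 2 acetylsyncarpic acid
Product: 3 3-hydroxy-4,4,6,6-tetramethylcyclohex-2-ene-1,5-dione (syncarpic acid)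
Conditions: 6 M HCl (aq), reflux
Reagents that add atoms: none
Why: Acid-mediated retro-Claisen deacylation of the β-triketone should release the parent cyclic 1,3-dione and acetic acid.

Step 3
Reactants: 3 syncarpic acid
Product: 4 2-bromo-3-hydroxy-4,4,6,6-tetramethylcyclohex-2-ene-1,5-dione (2-bromosyncarpic acid)
Conditions: NBS (1.0 equiv), CH2Cl2, 0 °C
Reagents that add atoms: N-bromosuccinimide, O=C1CCC(=O)N1Br
Why: Electrophilic α-bromination of a cyclic 1,3-dione enol at its only enolisable carbon; the bromine blocks C-alkylation in step 7 and arms C4a for step 8.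

Step 4
Reactants: 5 3-methylbutanal (isovaleraldehyde); 6 potassium trifluoro[(E)-2-phenylethenyl]borate
Product: 7 (2S,3E)-4-phenyl-2-(propan-2-yl)but-3-enal
Conditions: (2R,5R)-5-benzyl-2-tert-butyl-3-methylimidazolidin-4-one·TFA (20 mol%), (NH4)2Ce(NO3)6, NaHCO3, H2O, DME, −50 °C
Reagents that add atoms: none
Why: SOMO-activation aminocatalysis (enantioselective α-vinylation of aldehydes with vinyl trifluoroborates): tetravalent cerium oxidises the E-enamine to a radical cation that adds to the boron-bearing carbon of 6 and, after a second oxidation and loss of boron, gives the E-alkene; the benzyl and tert-butyl groups of the (2R,5R) catalyst leave the Re face of the α-carbon open, which should set C3 as S.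

Step 5
Reactants: 7 (2S,3E)-4-phenyl-2-(propan-2-yl)but-3-enal
Product: 8 [(1E,3S)-3-(dimethoxymethyl)-4-methylpent-1-en-1-yl]benzene
Conditions: MeOSiMe3, TMSOTf (cat.), CH2Cl2, −78 °C
Reagents that add atoms: methoxytrimethylsilane, CO[Si](C)(C)C
Why: Silyl-triflate-catalysed acetalisation runs aprotically at low temperature, so the enolisable α-vinyl stereocentre should not epimerise and the double bond should not move into conjugation.

Step 6
Reactants: 8 [(1E,3S)-3-(dimethoxymethyl)-4-methylpent-1-en-1-yl]benzene
Product: 9 (3S)-3-(dimethoxymethyl)-4-methylpent-1-ene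
Conditions: ethylene (5 bar), second-generation Grubbs catalyst (5 mol%), CH2Cl2, 40 °C
Reagents that add atoms: ethylene, C=C
Why: Ethenolysis (cross-metathesis with ethylene) should cut the styryl double bond to the terminal vinyl group and styrene without touching the adjacent stereocentre.

Step 7
Reactants: 9 (3S)-3-(dimethoxymethyl)-4-methylpent-1-ene; 4 2-bromosyncarpic acid
Product: 11 2-bromo-3-{[(2S)-1-methoxy-2-(propan-2-yl)but-3-en-1-yl]oxy}-4,4,6,6-tetramethylcyclohex-2-ene-1,5-dione (both acetal epimers), via α-chloro ether 10 (not isolated)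
Conditions: AcCl, ZnBr2 (1 mol%), CH2Cl2, 0 °C to rt; then 4, iPr2NEt (1.0 equiv to 4), CH2Cl2, −20 °C to 0 °C
Reagents that add atoms: none
Why: Zinc-catalysed exchange of one methoxy group for chloride with acetyl chloride gives the α-chloro ether, which should O-alkylate the ammonium enolate of 4 as alkoxymethyl chlorides do with 1,3-dione enolates (C-alkylation is blocked by bromine), leaving C3 untouched and the new acetal centre as a mixture.

Step 8
Reactants: 11 mixed acetal; 12 2-bromopropane
Product: 13 (3S,4S)-2-methoxy-6,6,8,8-tetramethyl-4-(2-methylpropyl)-3-(propan-2-yl)-3,4-dihydro-2H-chromene-5,7(6H,8H)-dione (both C2 epimers)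
Conditions: NiBr2·glyme (10 mol%), 4,4'-di-tert-butyl-2,2'-bipyridine (12 mol%), Mn powder, DMA, 25 °C, slow addition of 12
Reagents that add atoms: none
Why: Proposed new method: oxidative addition of zerovalent nickel into the enone-activated C4a–Br bond gives an alkenylnickel that inserts the pendant C4=CH2 group in a 6-exo-trig syn-migratory insertion (ring B closes through the C4–C4a bond), and the resulting primary alkylnickel captures the isopropyl radical formed from 12 by halogen-atom abstraction and reductively eliminates the CH2–CH(CH3)2 bond, with Mn turning the catalyst over. The closest known reaction type is the nickel-catalysed reductive 1,2-dicarbofunctionalisation (cyclisation/cross-electrophile coupling) of alkenes tethered to aryl bromides with alkyl bromides; new here are the alkenyl bromide of a vinylogous ester, the acetal tether and the six-membered ring. C4 is set in the insertion through a chair-like transition state with the C3 isopropyl group and the incipient CH2–Ni arm both equatorial, which should give the 3,4-trans (3S,4S) relationship from the fixed 3S centre; the epimeric acetal carbon has no bearing because it is re-set in step 9. The step needs cyclisation to outrun direct alkenyl–isopropyl coupling and β-hydride elimination: insertion is unimolecular while radical capture is bimolecular, so slow addition of 12 favours the sequence, and two-electron oxidative addition selects the activated sp2 C–Br bond of 11 over the secondary alkyl bromide. A metallated C4a is chosen over a free C4 radical because an alkyl radical at C4 would add 5-exo to C8a, the β-carbon of the enone.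

Step 9
Reactants: 13 cyclic 2-methoxy acetal; 3 syncarpic acid
Product: 14 ericifolione, (2R,3S,4S)-2-(2-hydroxy-3,3,5,5-tetramethyl-4,6-dioxocyclohex-1-en-1-yl)-6,6,8,8-tetramethyl-4-(2-methylpropyl)-3-(propan-2-yl)-3,4-dihydro-2H-chromene-5,7(6H,8H)-dione
Conditions: 3 (1.2 equiv), BF3·OEt2 (20 mol%), 4 Å MS, CH2Cl2, −40 °C to 0 °C
Reagents that add atoms: none
Why: Lewis-acid-mediated ionisation of the acetal and C-alkylation of the 1,3-dione (Mukaiyama-type acetal substitution, equivalent to a Knoevenagel/oxa-Michael sequence); C2 should settle under thermodynamic control through reversible retro-oxa-Michael/oxa-Michael ring opening on the 2R epimer, whose half-chair has the syncarpyl group equatorial and cis to the axial C3 isopropyl group while the C4 isobutyl group stays pseudoaxial.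

**Compound list**

1 | 2',4',6'-trihydroxyacetophenone | CC(=O)c1c(O)cc(O)cc1O | starting material
2 | 2-acetyl-3-hydroxy-4,4,6,6-tetramethylcyclohex-2-ene-1,5-dione (acetylsyncarpic acid) | CC(=O)C1=C(O)C(C)(C)C(=O)C(C)(C)C1=O | intermediate
3 | 3-hydroxy-4,4,6,6-tetramethylcyclohex-2-ene-1,5-dione (syncarpic acid) | O=C1C=C(O)C(C)(C)C(=O)C1(C)C | intermediate
4 | 2-bromo-3-hydroxy-4,4,6,6-tetramethylcyclohex-2-ene-1,5-dione (2-bromosyncarpic acid) | O=C1C(Br)=C(O)C(C)(C)C(=O)C1(C)C | intermediate
5 | 3-methylbutanal (isovaleraldehyde) | CC(C)CC=O | starting material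
6 | potassium trifluoro[(E)-2-phenylethenyl]borate | [K+].F[B-](F)(F)/C=C/c1ccccc1 | starting material
7 | (2S,3E)-4-phenyl-2-(propan-2-yl)but-3-enal | O=C[C@@H](C(C)C)/C=C/c1ccccc1 | intermediate
8 | [(1E,3S)-3-(dimethoxymethyl)-4-methylpent-1-en-1-yl]benzene | COC(OC)[C@@H](C(C)C)/C=C/c1ccccc1 | intermediate
9 | (3S)-3-(dimethoxymethyl)-4-methylpent-1-ene | COC(OC)[C@@H](C(C)C)C=C | intermediate
10 | (3S)-3-[chloro(methoxy)methyl]-4-methylpent-1-ene (α-chloro ether, both epimers, not isolated) | COC(Cl)[C@@H](C(C)C)C=C | intermediate
11 | 2-bromo-3-{[(2S)-1-methoxy-2-(propan-2-yl)but-3-en-1-yl]oxy}-4,4,6,6-tetramethylcyclohex-2-ene-1,5-dione (both acetal epimers) | COC(OC1=C(Br)C(=O)C(C)(C)C(=O)C1(C)C)[C@@H](C(C)C)C=C | intermediate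
12 | 2-bromopropane | CC(C)Br | starting material
13 | (3S,4S)-2-methoxy-6,6,8,8-tetramethyl-4-(2-methylpropyl)-3-(propan-2-yl)-3,4-dihydro-2H-chromene-5,7(6H,8H)-dione (both C2 epimers) | CC(C)C[C@@H]1C2=C(OC(OC)[C@H]1C(C)C)C(C)(C)C(=O)C(C)(C)C2=O | intermediate
14 | ericifolione | CC(C)C[C@@H]1C2=C(O[C@@H](C3=C(O)C(C)(C)C(=O)C(C)(C)C3=O)[C@H]1C(C)C)C(C)(C)C(=O)C(C)(C)C2=O | target

**Step count and risks**

Total step count: 9. Longest linear sequence: 6 steps (5 → 7 → 8 → 9 → 11 → 13 → 14; the branch 1 → 2 → 3 → 4 → 11 → 13 → 14 is equally long).

Most likely to fail, first: step 8, the key step. The alkenylnickel may couple directly with the isopropyl radical before it inserts the alkene; the cyclised alkylnickel may undergo β-hydride elimination; and metal halides may cleave the acid-labile mixed acetal. The fallback uses known chemistry and sets out from 11. Cross-metathesis with 3-methylbut-1-ene (second-generation Grubbs catalyst, CH2Cl2, 40 °C, sealed) should give 2-bromo-3-{[(2S,3E)-1-methoxy-5-methyl-2-(propan-2-yl)hex-3-en-1-yl]oxy}-4,4,6,6-tetramethylcyclohex-2-ene-1,5-dione F1, which already carries the full isobutyl carbon chain. A tin-hydride 6-exo-trig alkenyl radical cyclisation (Bu3SnH, AIBN, benzene, 80 °C, syringe-pump addition) then closes the same C4–C4a bond through the same chair-like arrangement and comes back to the route at 13.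

Second: step 7. The α-chloro ether may lose HCl to a 1-methoxydiene, which would erase C3, and the acylal-like product may hydrolyse on work-up. The fallback sets out from 9 and replaces the chloro ether by an N,O-acetal salt that cannot eliminate in this way. TESOTf and 2,4,6-collidine (CH2Cl2, 0 °C) should convert 9 into 1-[(2S)-1-methoxy-2-(propan-2-yl)but-3-en-1-yl]-2,4,6-trimethylpyridin-1-ium trifluoromethanesulfonate F2. Displacement of collidine by the enol oxygen of 4 (0 °C to rt) comes back to the route at 11.

Third: step 9. Proton loss from the C2 oxocarbenium or alkylidene intermediates would epimerise C3, and incomplete equilibration at C2 would give poor diastereoselectivity. The fallback sets out from 13 and replaces the Lewis-acid substitution by a condensation on the free aldehyde. Mild hydrolysis (AcOH, H2O, THF, 40 °C) should give the lactol (3S,4S)-2-hydroxy-6,6,8,8-tetramethyl-4-(2-methylpropyl)-3-(propan-2-yl)-3,4-dihydro-2H-chromene-5,7(6H,8H)-dione F3. Its open-chain aldehyde should undergo Knoevenagel condensation with 3 (ethylenediammonium diacetate, 10 mol%, CH2Cl2, 25 °C), and oxa-Michael ring closure under the same thermodynamic control comes back to the route at 14.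

**Further compounds**

F1 | step 8 | 2-bromo-3-{[(2S,3E)-1-methoxy-5-methyl-2-(propan-2-yl)hex-3-en-1-yl]oxy}-4,4,6,6-tetramethylcyclohex-2-ene-1,5-dione | COC(OC1=C(Br)C(=O)C(C)(C)C(=O)C1(C)C)[C@@H](C(C)C)/C=C/C(C)C
F2 | step 7 | 1-[(2S)-1-methoxy-2-(propan-2-yl)but-3-en-1-yl]-2,4,6-trimethylpyridin-1-ium trifluoromethanesulfonate | COC([C@@H](C(C)C)C=C)[n+]1c(C)cc(C)cc1C.[O-]S(=O)(=O)C(F)(F)F
F3 | step 9 | (3S,4S)-2-hydroxy-6,6,8,8-tetramethyl-4-(2-methylpropyl)-3-(propan-2-yl)-3,4-dihydro-2H-chromene-5,7(6H,8H)-dione | CC(C)C[C@@H]1C2=C(OC(O)[C@H]1C(C)C)C(C)(C)C(=O)C(C)(C)C2=O
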